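The data are simulated for substances that don't exist; scatter was added.

The quantity asked is a ratio, monomer in chains over chains begun, so each flask needs a numerator and a count of chains.

common to all: free monomer 0.050 M
- Tuesday's: protic impurity 0.015 M; initiator 2.9 mol%; run made earlier
- Friday's: protic impurity 0.015 M; initiator 4.8 mol%; run made earlier
- Saturday's: protic impurity 0.015 M; initiator 8.7 mol%; run made earlier
- south-east: protic impurity 0.0150 M; initiator 10 mol%; time 3.0 d
- south-west: protic impurity 0.0150 M; initiator 2.5 mol%; time 3.0 d

| Tuesday's: time / d | Tuesday's: monomer in chains / % | Friday's: time / d | Friday's: monomer in chains / % | Saturday's: time / d | Saturday's: monomer in chains / % |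
|---|---|---|---|---|---|
| 0.250 | 22 | 0.250 | 33 | 0.250 | 49 |
| 0.833 | 45 | 0.833 | 50 | 0.417 | 54 |
| 1.25 | 51 | 1.25 | 51 | 0.833 | 55 |
| 2.00 | 52 | 2.00 | 55 | 1.67 | 57 |
| 3.00 | 53 | 3.00 | 54 | 3.00 | 53 |

(readings scatter by 1.5 percentage points)

- the average divides the monomer in chains by the number of chains begun, living and dead together
- the analysis behind the earlier runs scatters by 1.5 percentage points, standard deviation
- the earlier runs do not show the number of chains; that part of a forecast is a guess

* which of the two ends with the longer chains by the average number of monomer units in a chain (chains begun, living or dead) ("neither" if they lie within 10%) (south-east / south-west / neither)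
* average number of monomer units in a chain (chains begun, living or dead) at the end, south-east
* average number of monomer units in a chain (chains begun, living or dead) at the end, south-west

The numerator can be read. Tuesday's, Friday's and Saturday's runs end at 53%, 54% and 53%, at loadings from 2.9 mol% to 8.7 mol%. Their mean is 53.3%, the ceiling share, meaning monomer in chains at the end as a part of the free monomer charged. Tuesday's run read 51% by 1.25 d. If time goes inversely with loading, south-west gets there near 1.45 d, earlier than 3.0 d.

The denominator is disputed, and the readings do not show it. The first chemist holds one chain per initiator, as in a living polymerisation, so the length is ceiling share over loading: 5.33 in south-east and 21.3 in south-west. His ground is that the readings at 0.250 d climb from 22% to 33% to 49% with loading, while c(protic impurity) stays at 0.015 M. The second chemist holds that each protic impurity begins a chain too, as in chain transfer. She notes that c(protic impurity) is 0.0150 M, more than c(initiator) in either flask, and gets 1.33 and 1.64. My own reckoning is the first chemist's.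

The forecast differs from it, giving south-west as longer, with 3 for south-east and 8 for south-west: “I take values between these limits”.

South-west ends at 22.6 and south-east at 5.66, so south-west has the longer chains.

    free monomer + initiator → living end + monomer in chains (k = 35.0 M⁻¹ h⁻¹)
    free monomer + living end → monomer in chains + living end, rate k2*[living end]*[free monomer] (k = 54.0 M⁻¹ h⁻¹)
    monomer in chains + living end → free monomer + living end, rate k3*[living end] as long as [monomer in chains] is above zero (k = 0.440 h⁻¹)
    free monomer + initiator → spent initiator (k = 2.20 M⁻¹ h⁻¹)
    protic impurity + free monomer → quenched substrate (k = 8.50 M⁻¹ h⁻¹)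

South-west holds 0.00118 M of living end from 0.00125 M of initiator, and beginning outran spending by 16 at the start. As a correction of one part in that ratio, ceiling share over loading becomes 22.7. In a flask like south-west but at 0.020 M free monomer, protic impurity 0.750 equiv, the length is 0.0186, with quenched substrate at 73.9% and monomer in chains at 0.0437%; living end and spent initiator there sum to 5.00 × 10⁻⁴ M, against 5.00 × 10⁻⁴ M of initiator charged, so the second chemist's extra chains do not appear in that flask.

With 1.5 mol% of initiator, south-west's recipe otherwise, the ceiling share gives 35.5, corrected 37.8. The computed length is 35.7, with monomer in chains at 50.4%.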